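At early times coupling and quench compete for the starting material, so I turn each constant into a time at the charged amounts.

    starting material + coupling partner → intermediate + by-product (k1 = 720 M⁻¹ s⁻¹)
    intermediate → target (k2 = 0.34 s⁻¹)
    starting material + protic impurity → quenched substrate (k3 = 15000 M⁻¹ s⁻¹)
    target ⇌ isomer of the product (K4 = 0.71, k4 = 0.15 s⁻¹)

starting material 0.20 mM; coupling partner 0.200 mM; protic impurity 0.0400 mM; time 10 min

* the state of affairs at 10 min: stopped, and by what, or still going (forward and back rates have come level / all of the starting material has reacted / the coupling partner has run out first / it is still moving)
* target at 10 min, in percent of the starting material charged

- the reaction counts as stopped when no species that holds the starting material changes by six tenths of a point or more over the second half of the time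
- run time (flask): 10 min

In the flask, coupling by itself gives the starting material a half-life of 0.080 min, but the quench by itself gives 1.2 s, which is shorter, and coupling starts at 0.24 of the quench rate. The protic impurity has a half-life of 0.231 s at the charged starting material, far shorter than that of coupling, so I count its charge as quenched substrate. That leaves 0.160 mM to couple, less than the 0.200 mM of coupling partner, so the starting material is the limiting reagent. Even on the final excess of partner, the half-life of the starting material by coupling is 24.1 s, short against 10 min. The intermediate has a half-life of 2.0 s, and target and isomer relax with one of 1.92 s, both short against the run. So I estimate the end share of target Y, the share of starting material the impurity does not take divided by one plus the equilibrium constant 0.71, at 46.8%.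

The forecast says all of the starting material has reacted, with 46.8% of target (range 46% to 47.5%), since “the starting material, not the partner, runs out”. It rests on the same grounds as my reckoning, so neither checks the other.

The simulation of the flask gives all of the starting material has reacted, with 46.8% of target at 10.0 min, against Y of 46.8%; quenched substrate stands at 20.0%, the isomer at 33.2%, and 20% of the charged coupling partner remains. In the neighbouring flask, with 0.010 mM of protic impurity, 0.190 mM is left to couple, still less than the partner, and Y becomes 55.6%. That flask gives 55.5% of target at 10.0 min, with 5.00% of quenched substrate and 0.064% of the starting material left.

(All constants stand for no real mixture; no experiment stands behind them.)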